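The ten-membered carbocycle C1–C10 holds its ketone (C3) and its glycol (C8, C9) in the array C3(=O)–C2–C1–C10–C9–C8. This is the retron of an anionic oxy-Cope ring expansion followed by syn-dihydroxylation. (R)-Carvone supplies C3–C8, C11–C13 and C15. It is oxidised to a cyclohexane trans-fused to a methylene-tetrahydrofuran (the lactone ring in masked form) that bears a 3-vinyl carbinol and an 8-(Z)-propenyl group. One [3,3] shift breaks C3–C8 and joins C1 to C10. It opens the six-membered ring into the cyclodecenone, unveils the ketone, sets C10 and leaves an E-alkene at C8=C9. Both C3 epimers of the carbinol should converge on this product.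

Key step: step 11

Remark on descriptors: all atoms carry their target numbers (C3 ring ketone, C4 carbinol carbon with methyl C15, C5 CH–O-acyl, C6 CH–O of the lactone, C7, C8 CHOH, C9 CH–O-acyl, C10 with methyl C14, C1 and C2 the CH2 groups, C11(=C13H2)–C12 the lactone carbons); β is the ring face of the C6–O bond and α the face of the C7–C11 bond.
Remark on supply: (R)-2-methylbutanoic acid is taken as commercially available in enantiopure form.

Step 1
Reactants: 1 (R)-(−)-carvone
Product: 2 (R)-5-(3-chloroprop-1-en-2-yl)-2-methylcyclohex-2-en-1-one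
Conditions: NCS, PhSeCl (cat.), CH2Cl2, rt
Reagents that add atoms: N-chlorosuccinimide, O=C1CCC(=O)N1Cl
Why: Selenium-catalysed ene-type allylic chlorination touches only the electron-rich 1,1-disubstituted alkene, because the enone C=C is deactivated, and it leaves C7 untouched.

Step 2
Reactants: 2 (R)-5-(3-chloroprop-1-en-2-yl)-2-methylcyclohex-2-en-1-one
Product: 4 (5S,6S)-5-(3-chloroprop-1-en-2-yl)-6-hydroxy-2-methylcyclohex-2-en-1-one (6β-OH trans to the 7α side chain), via potassium dienolate 3 (not isolated)
Conditions: KHMDS, THF, −78 °C; 2-(phenylsulfonyl)-3-phenyloxaziridine; AcOH, −78 °C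
Reagents that add atoms: 2-(phenylsulfonyl)-3-phenyloxaziridine, O=S(=O)(N1OC1c1ccccc1)c1ccccc1
Why: Kinetic α'-enolisation and Davis oxaziridine hydroxylation, in which the oxidant reaches C6 anti to the C7 side chain and gives the trans (diequatorial, also thermodynamically preferred) ketol.

Step 3
Reactants: 4 (5S,6S)-5-(3-chloroprop-1-en-2-yl)-6-hydroxy-2-methylcyclohex-2-en-1-one
Product: 5 7α-(3-chloroprop-1-en-2-yl)-4-methylcyclohex-3-ene-5α,6β-diol
Conditions: NaBH4, CeCl3·7H2O, MeOH, −78 °C
Reagents that add atoms: none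
Why: Luche 1,2-reduction with axial hydride delivery from the β face gives the quasi-equatorial 5α-alcohol, as in the reduction of carvone to cis-carveol, and spares the allylic chloride.

Step 4
Reactants: 5 7α-(3-chloroprop-1-en-2-yl)-4-methylcyclohex-3-ene-5α,6β-diol
Product: 6 6-methyl-3-methylidene-2,3,3a,4,7,7a-hexahydro-1-benzofuran-7-ol (trans-fused 6β,12-ether; 5α-OH)
Conditions: NaH, THF, 0 °C to rt
Reagents that add atoms: none
Why: Intramolecular Williamson etherification (5-exo-tet) is open only to O6, because O5 would have to bridge the ring 1,3-diaxially, and it closes the trans-fused ring that later becomes the lactone.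

Step 5
Reactants: 6 trans-fused 6β,12-ether 5α-ol
Product: 7 3α,4α-epoxide of 6
Conditions: m-CPBA, CH2Cl2, 0 °C
Reagents that add atoms: m-chloroperbenzoic acid, OOC(=O)c1cccc(Cl)c1
Why: Henbest hydroxyl-directed peracid epoxidation, in which the quasi-equatorial 5α-OH delivers oxygen to the α face of the more nucleophilic trisubstituted alkene while the 1,1-disubstituted allylic-ether alkene reacts more slowly.

Step 6
Reactants: 7 3α,4α-epoxide of 6
Product: 8 3β,4α,5α-triol (4β-methyl)
Conditions: HClO4 (cat.), THF/H2O, 0 °C to rt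
Reagents that add atoms: water, O
Why: Acid-catalysed epoxide hydrolysis under Fürst–Plattner control, because in the locked trans-fused bicycle only attack of water at C3 from the β face is trans-diaxial (as for trans-limonene oxide) and C4 is inductively deactivated by O5, so C4 keeps its α-oxygen.

Step 7
Reactants: 8 3β,4α,5α-triol
Product: 9 4α,5α-O-isopropylidene-3β-ol
Conditions: 2,2-dimethoxypropane, PPTS (cat.), CH2Cl2, rt
Reagents that add atoms: 2,2-dimethoxypropane, COC(C)(C)OC
Why: Acid-catalysed transketalisation picks the cis 4α,5α-diol, because the 3β and 4α hydroxyls are trans-diaxial and cannot be bridged, and it leaves 3-OH free.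

Step 8
Reactants: 9 4α,5α-O-isopropylidene-3β-ol
Product: 10 4α,5α-O-isopropylidene-3-ketone
Conditions: Dess–Martin periodinane, CH2Cl2, rt
Reagents that add atoms: none
Why: Dess–Martin oxidation of the only free (axial, secondary) alcohol under near-neutral conditions that spare the ketal, the allyl ether and the alkene.

Step 9
Reactants: 10 4α,5α-O-isopropylidene-3-ketone; 11 (Z)-1-bromoprop-1-ene
Product: 13 8β-[(Z)-prop-1-enyl]-3-ketone, via lithium dienolate 12 (not isolated)
Conditions: Pd2(dba)3 (cat.), Q-Phos (cat.), LiHMDS (2.2 equiv), toluene/THF, rt; AcOH, −78 °C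
Reagents that add atoms: 11 (Z)-1-bromoprop-1-ene, C/C=C\Br
Why: Palladium-catalysed α-alkenylation of a ketone enolate with retention of the Z geometry of 11; C4 is quaternary so only C8 can enolise, the product rests as dienolate 12, and kinetic axial α-protonation gives the β,γ-unsaturated ketone with the propenyl group equatorial (8β, trans to C7–C11), which is also the thermodynamic epimer.

Step 10
Reactants: 13 8β-[(Z)-prop-1-enyl]-3-ketone; 14 vinylmagnesium bromide
Product: 15 3β-vinyl-3α-ol (8β-(Z)-propenyl)
Conditions: LaCl3·2LiCl, THF, −20 °C; AcOH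
Reagents that add atoms: 14 vinylmagnesium bromide, C=C[Mg]Br
Why: Lanthanide-promoted Grignard 1,2-addition outruns enolisation of the acidic ketone, attack anti to the dioxolane (β face) should give mainly the 3β-vinyl 3α-ol, and this centre is erased in step 11.

Step 11
Reactants: 15 3β-vinyl-3α-ol (8β-(Z)-propenyl)
Product: 18 (8E)-10α-methylcyclodec-8-en-3-one (6β,12-ether; 4α,5α-acetonide), via potassium alkoxide 16 (not isolated), via potassium enolate 17 (not isolated)
Conditions: KH, 18-crown-6, THF, 0 to 40 °C; AcOH, −78 °C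
Reagents that add atoms: none
Why: Deprotonation gives alkoxide 16, whose charge-accelerated concerted [3,3]-sigmatropic shift (the anionic oxy-Cope rearrangement of 1,2-dialkenylcyclohexanols to cyclodec-5-enones is the closest known type) cleaves C3–C8 and joins C1 to C10 to give enolate 17, which is protonated on quench. The ten-membered ring is closed by four-atom ring expansion of the six-membered ring C3–C8 through a chair-like six-centre array, while the oxygen ring closed in step 4 is untouched. C10 is the only new stereocentre and is set by suprafacial chirality transfer from C8 (8β-alkenyl) through the Z-propenyl group, which gives 10α-methyl (10R). The step needs E geometry at C8=C9, and A(1,3) strain between the Z-methyl group and C7 allows only the rotamer about C8–C9 that holds C10 anti to C7, so the path to the Z-alkene and the C10 epimer is closed. Because C3 becomes trigonal both carbinol epimers should converge, the 3α-vinyl epimer through an all-chair array and 15 through a boat form of the carbocycle (C3 and C6 as bow and stern, alkoxide oxygen flagpole, vinyl quasi-equatorial, C4–C5 torsion relaxed to suit the dioxolane) that has the same C2–C3–C8–C9 torsion. Enolate 17 meets no internal electrophile because the lactone is still an ether and the esters are still a ketal, which is why C12 oxidation and acylation come later.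

Step 12
Reactants: 18 (8E)-10α-methylcyclodec-8-en-3-one (6β,12-ether; 4α,5α-acetonide)
Product: 19 (8E)-6β,12-olide (α-methylene-γ-lactone; 4α,5α-acetonide)
Conditions: CrO3, 3,5-dimethylpyrazole, CH2Cl2, −20 °C
Reagents that add atoms: chromium trioxide, O=[Cr](=O)=O
Why: Chromium(VI) allylic oxidation, a known way from 3-methylenetetrahydrofurans to α-methylene-γ-butyrolactones, attacks C12–H2 because it is both allylic and α to oxygen, whereas the allylic C7–H and C10–H are tertiary and hindered.

Step 13
Reactants: 19 (8E)-6β,12-olide (4α,5α-acetonide)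
Product: 20 (8E)-4α,5α-dihydroxy-3-oxo-6β,12-olide
Conditions: AcOH/H2O (4:1), 40 °C
Reagents that add atoms: none
Why: Mild acid hydrolysis of the ketal, eased by its tertiary C4–O bond, is kept weak enough to avoid transannular carbonyl-ene or Prins closure between C3=O and C8=C9.

Step 14
Reactants: 20 (8E)-4α,5α-dihydroxy-3-oxo-6β,12-olide; 21 (R)-2-methylbutanoic acid
Product: 22 (8E)-5α-O-[(R)-2-methylbutanoyl]-4α-hydroxy-3-oxo-6β,12-olide
Conditions: DCC, DMAP (cat.), CH2Cl2, 0 °C to rt
Reagents that add atoms: 21 (R)-2-methylbutanoic acid, CC[C@@H](C)C(=O)O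
Why: Steglich esterification finds a single acylable hydroxyl (secondary 5-OH, since 4-OH is tertiary), and low temperature with catalytic DMAP keeps the α-stereocentre of 21 intact.

Step 15
Reactants: 22 (8E)-5α-O-[(R)-2-methylbutanoyl]-4α-hydroxy-3-oxo-6β,12-olide
Product: 23 8β,9α-diol of 22
Conditions: OsO4 (cat.), NMO, acetone/H2O, 0 °C
Reagents that add atoms: N-methylmorpholine N-oxide, C[N+]1([O-])CCOCC1; water, O
Why: Upjohn syn-dihydroxylation selects the strained electron-rich E-alkene over the electron-poor α-methylene lactone, and osmium adds to the peripheral face of the conformer with H7 eclipsing C8=C9 (the face opposite to the broken C3–C8 bond), which gives the 8β,9α (8R,9R) diol, the sense also favoured by (DHQD)2PHAL if reagent control is wanted.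

Step 16
Reactants: 23 8β,9α-diol of 22; 24 3-methylbutanoic (isovaleric) anhydride
Product: 25 target CNP0269576.1
Conditions: 24 (1 equiv), DMAP (cat.), 2,4,6-collidine, CH2Cl2, −40 °C
Reagents that add atoms: 24 3-methylbutanoic anhydride, CC(C)CC(=O)OC(=O)CC(C)C
Why: Kinetically controlled DMAP-catalysed monoacylation should go to 9-OH, because 8-OH is flanked by the ring-fusion carbon C7 and lies next to the lactone, and 4-OH is tertiary.

Compound list
1 | (R)-(−)-carvone | CC1=CC[C@H](CC1=O)C(C)=C | starting material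
2 | (R)-5-(3-chloroprop-1-en-2-yl)-2-methylcyclohex-2-en-1-one | CC1=CC[C@H](CC1=O)C(=C)CCl | intermediate
3 | potassium cross-conjugated dienolate of 2 (not isolated) | [K+].[O-]C1=C[C@H](C(=C)CCl)CC=C1C | intermediate
4 | (5S,6S)-5-(3-chloroprop-1-en-2-yl)-6-hydroxy-2-methylcyclohex-2-en-1-one | C1=C(C)C(=O)[C@@H](O)[C@H](C(=C)CCl)C1 | intermediate
5 | 7α-(3-chloroprop-1-en-2-yl)-4-methylcyclohex-3-ene-5α,6β-diol | C1=C(C)[C@H](O)[C@@H](O)[C@H](C(=C)CCl)C1 | intermediate
6 | trans-fused 6-methyl-3-methylidene-2,3,3a,4,7,7a-hexahydro-1-benzofuran-7-ol (5α-OH) | C1=C(C)[C@H](O)[C@H]2OCC(=C)[C@@H]2C1 | intermediate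
7 | 3α,4α-epoxide of 6 | [C@@H]12O[C@]1(C)[C@H](O)[C@H]3OCC(=C)[C@@H]3C2 | intermediate
8 | 3β,4α,5α-triol | O[C@H]1[C@](C)(O)[C@H](O)[C@H]2OCC(=C)[C@@H]2C1 | intermediate
9 | 4α,5α-O-isopropylidene-3β-ol | O[C@H]1[C@]2(C)OC(C)(C)O[C@@H]2[C@H]3OCC(=C)[C@@H]3C1 | intermediate
10 | 4α,5α-O-isopropylidene-3-ketone | O=C1[C@]2(C)OC(C)(C)O[C@@H]2[C@H]3OCC(=C)[C@@H]3C1 | intermediate
11 | (Z)-1-bromoprop-1-ene | C/C=C\Br | starting material
12 | lithium dienolate of 13 (not isolated) | [Li+].[O-]C1=C(/C=C\C)[C@H]2C(=C)CO[C@@H]2[C@H]3OC(C)(C)O[C@@]13C | intermediate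
13 | 8β-[(Z)-prop-1-enyl]-3-ketone | O=C1[C@]2(C)OC(C)(C)O[C@@H]2[C@H]3OCC(=C)[C@@H]3[C@H]1/C=C\C | intermediate
14 | vinylmagnesium bromide | C=C[Mg]Br | starting material
15 | 3β-vinyl-3α-ol with 8β-(Z)-propenyl group | C=C[C@@]1(O)[C@]2(C)OC(C)(C)O[C@@H]2[C@H]3OCC(=C)[C@@H]3[C@H]1/C=C\C | intermediate
16 | potassium alkoxide of 15 (not isolated) | [K+].C=C[C@@]1([O-])[C@]2(C)OC(C)(C)O[C@@H]2[C@H]3OCC(=C)[C@@H]3[C@H]1/C=C\C | intermediate
17 | potassium C2=C3 enolate of 18 (not isolated) | [K+].[O-]/C1=C/C[C@@H](C)/C=C/[C@H]2C(=C)CO[C@@H]2[C@H]3OC(C)(C)O[C@@]13C | intermediate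
18 | (8E)-10α-methylcyclodec-8-en-3-one, 6β,12-ether, 4α,5α-acetonide | O=C1CC[C@@H](C)/C=C/[C@H]2C(=C)CO[C@@H]2[C@H]3OC(C)(C)O[C@@]13C | intermediate
19 | (8E)-6β,12-olide (α-methylene-γ-lactone), 4α,5α-acetonide | O=C1CC[C@@H](C)/C=C/[C@H]2C(=C)C(=O)O[C@@H]2[C@H]3OC(C)(C)O[C@@]13C | intermediate
20 | (8E)-4α,5α-dihydroxy-3-oxo-6β,12-olide | O=C1CC[C@@H](C)/C=C/[C@H]2C(=C)C(=O)O[C@@H]2[C@@H](O)[C@@]1(C)O | intermediate
21 | (R)-2-methylbutanoic acid | CC[C@@H](C)C(=O)O | starting material
22 | (8E)-5α-O-[(R)-2-methylbutanoyl]-4α-hydroxy-3-oxo-6β,12-olide | O=C1CC[C@@H](C)/C=C/[C@H]2C(=C)C(=O)O[C@@H]2[C@@H](OC(=O)[C@H](C)CC)[C@@]1(C)O | intermediate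
23 | 8β,9α-diol of 22 | O=C1CC[C@@H](C)[C@@H](O)[C@H](O)[C@H]2C(=C)C(=O)O[C@@H]2[C@@H](OC(=O)[C@H](C)CC)[C@@]1(C)O | intermediate
24 | 3-methylbutanoic (isovaleric) anhydride | CC(C)CC(=O)OC(=O)CC(C)C | starting material
25 | CNP0269576.1 | C=C1C(=O)O[C@H]2[C@H]1[C@@H](O)[C@H](OC(=O)CC(C)C)[C@H](C)CCC(=O)[C@](C)(O)[C@@H]2OC(=O)[C@H](C)CC | target

Total step count: 16. Longest linear sequence: 16 (from 1).

Steps most likely to fail

Step 9 (α-alkenylation).
- What may go wrong: coupling at the hindered enolate may be slow, the Z geometry may erode, or the β,γ-double bond may drift into conjugation in the basic medium.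
- Fallback, from 10 and back at 15: the Z-alkene is made by olefination instead of cross-coupling. TMSOTf/Et3N converts 10 to the trimethylsilyl enol ether F1. A Mukaiyama-type reaction with trimethyl orthoformate and BF3·OEt2 at −78 °C gives the 8β-(dimethoxymethyl) ketone F2. Vinylmagnesium bromide with LaCl3·2LiCl gives the carbinol dimethyl acetal F3. LiBF4 in wet MeCN frees the hydroxy aldehyde F4 without touching the dioxolane. A salt-free, Z-selective Wittig reaction with ethylidenetriphenylphosphorane then gives 15.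

Step 11 (ring expansion).
- What may go wrong: the boat-type conformer that the major carbinol epimer needs may be reached too slowly. Cleavage of the alkoxide, or leakage through the array that forms the Z-alkene, could then compete.
- Fallback, from 15 and back at 18: the rearrangement is entered with the C3 epimer, in which both alkenyl groups are equatorial. That epimer is made by delivering oxygen, not carbon, to the open β face. Treating 15 with n-BuLi then PhSCl triggers the Mislow–Evans sulfenate-to-sulfoxide shift and gives the allylic phenyl sulfoxide F5 with an exocyclic C3=C2 bond. Warming with P(OMe)3 in MeOH intercepts the sulfenate formed on the less hindered axial β face and gives the 3α-vinyl-3β-ol F6. Under the conditions of step 11, F6 rearranges through the all-chair array to 18.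

Step 16 (site-selective acylation).
- What may go wrong: acyl transfer may go to O8 instead of O9, the acyl group may migrate between the two, or O9 may be masked by transannular hemiketal formation with C3.
- Fallback, from 23 and back at 25: the bias is used instead of fought. TESCl/imidazole caps the more accessible O8 to give the 8-O-triethylsilyl ether F7. Excess 24 with DMAP at rt acylates O9, the remaining secondary hydroxyl, to give the 8-O-triethylsilyl 9-O-isovalerate F8. HF·pyridine then frees O8 to give 25.

Further compounds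
F1 | step 9 | trimethylsilyl enol ether of 10 | C[Si](C)(C)OC1=C[C@H]2C(=C)CO[C@@H]2[C@H]3OC(C)(C)O[C@@]13C
F2 | step 9 | 8β-(dimethoxymethyl)-3-ketone | O=C1[C@]2(C)OC(C)(C)O[C@@H]2[C@H]3OCC(=C)[C@@H]3[C@H]1C(OC)OC
F3 | step 9 | 3β-vinyl-3α-ol 8β-dimethyl acetal | C=C[C@@]1(O)[C@]2(C)OC(C)(C)O[C@@H]2[C@H]3OCC(=C)[C@@H]3[C@H]1C(OC)OC
F4 | step 9 | 3β-vinyl-3α-hydroxy 8β-carbaldehyde | C=C[C@@]1(O)[C@]2(C)OC(C)(C)O[C@@H]2[C@H]3OCC(=C)[C@@H]3[C@H]1C=O
F5 | step 11 | allylic phenyl sulfoxide with exocyclic C3=C2 (C1 anti to C4; mixture at sulfur) | O=S(c1ccccc1)C/C=C1/[C@]2(C)OC(C)(C)O[C@@H]2[C@H]3OCC(=C)[C@@H]3[C@H]1/C=C\C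
F6 | step 11 | 3α-vinyl-3β-ol (C3 epimer of 15) | C=C[C@]1(O)[C@]2(C)OC(C)(C)O[C@@H]2[C@H]3OCC(=C)[C@@H]3[C@H]1/C=C\C
F7 | step 16 | 8-O-triethylsilyl ether of 23 | O=C1CC[C@@H](C)[C@@H](O)[C@H](O[Si](CC)(CC)CC)[C@H]2C(=C)C(=O)O[C@@H]2[C@@H](OC(=O)[C@H](C)CC)[C@@]1(C)O
F8 | step 16 | 8-O-triethylsilyl 9-O-isovalerate | O=C1CC[C@@H](C)[C@@H](OC(=O)CC(C)C)[C@H](O[Si](CC)(CC)CC)[C@H]2C(=C)C(=O)O[C@@H]2[C@@H](OC(=O)[C@H](C)CC)[C@@]1(C)O
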